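The route rests on cutting the O1–C8a bond of the pyran ring. Oxygen sits on C5, C6, C8 and C8a of the benzo ring. Two-electron oxidation of the C5/C6 catechol therefore turns C8a into the β-carbon of a vinylogous ester (C8a=C4a–C5=O) that can exchange its alkoxy group. In one operation the tertiary carbinol oxygen adds to C8a, methanol departs and the 2H-chromene-5,6-dione results. The C2–O bond, and hence the S centre, stays untouched. The precursor is a 4,5-dimethoxy-o-quinone bearing at C3 a (Z)-3-hydroxy-3-methylpentenyl chain that ends in the (1R,3R)-dimethyl-methylidenecyclohexane. All three stereocentres are in place before ring closure.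

Key step: step 16

Locants: chromene numbering (O1, C2–C8a) is used for the bicycle. Primed numbers are used for the cyclohexane (C1' quaternary, C2' methylidene-bearing, C3' CHMe).

Assumption: (S)-1-phenylethylamine is taken to induce the same sense at the quaternary carbon of the 2,6-dimethyl imine as it does for 2-methylcyclohexanone imines. Enantiomeric purity is to be checked, and if needed raised by low-temperature crystallisation, at the octalone stage.

Step 1
Reactants: 1 2,6-dimethylcyclohexan-1-one (cis/trans mixture); 2 (S)-1-phenylethan-1-amine; 3 but-3-en-2-one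
Product: 6 (2R)-2,6-dimethyl-2-(3-oxobutyl)cyclohexan-1-one as C6 epimers, via ketimine 4 (not isolated), via adduct imine 5 (not isolated)
Conditions: cat. TsOH, PhMe, Dean–Stark, reflux; concentrate; 3, 40 °C; then 20% aq AcOH, rt
Reagents that add atoms: water, O
Why: Asymmetric Michael addition of a chiral imine through its secondary enamine tautomer (compact, aza-ene-like transition state), in which the phenylethyl group should shield one face so that C2 is set as R, while C6 stays unsettled and is corrected in step 2.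

Step 2
Reactants: 6 (2R)-2,6-dimethyl-2-(3-oxobutyl)cyclohexan-1-one
Product: 7 (4aR,8R)-4a,8-dimethyl-4,4a,5,6,7,8-hexahydronaphthalen-2(3H)-one
Conditions: NaOMe, MeOH, reflux
Reagents that add atoms: none
Why: Intramolecular aldol condensation (second half of a Robinson annulation) under equilibrating conditions, in which C8, being γ to the enone, epimerises via the dienolate to the equatorial methyl group trans to the axial angular methyl (no 1,3-diaxial Me/Me contact), so that C8 (the later C3') should be set as R by thermodynamic control.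

Step 3
Reactants: 7 (4aR,8R)-4a,8-dimethyl-4,4a,5,6,7,8-hexahydronaphthalen-2(3H)-one
Product: 8 (4aR,8R)-1,8a-epoxy-4a,8-dimethyloctahydronaphthalen-2(1H)-one (epoxide epimers)
Conditions: 30% H2O2, aq NaOH, MeOH, 0 °C → rt
Reagents that add atoms: hydrogen peroxide, OO
Why: Weitz–Scheffer nucleophilic epoxidation, routine for octalones of this type and for steroidal 4-en-3-ones; the two new oxirane centres need no control because both are erased in step 4.

Step 4
Reactants: 8 (4aR,8R)-1,8a-epoxy-4a,8-dimethyloctahydronaphthalen-2(1H)-one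
Product: 10 (2R,6R)-2-(but-3-yn-1-yl)-2,6-dimethylcyclohexan-1-one, via epoxy tosylhydrazone 9 (not isolated)
Conditions: TsNHNH2, AcOH–CH2Cl2 (1:1), −20 °C → rt
Reagents that add atoms: none
Why: Eschenmoser–Tanabe fragmentation, in which the hydrazone opens the oxirane and then loses sulfinate and N2 with cleavage of C1–C8a, unveiling the ring ketone and a terminal alkyne under weakly acidic conditions that should leave the C6 centre untouched.

Step 5
Reactants: 10 (2R,6R)-2-(but-3-yn-1-yl)-2,6-dimethylcyclohexan-1-one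
Product: 12 (1R,3R)-1-(but-3-yn-1-yl)-1,3-dimethyl-2-methylidenecyclohexane, via β-hydroxysilane 11 (not isolated)
Conditions: Me3SiCH2Li (2.5 equiv), CeCl3, THF, −78 → 0 °C, then H2O; crude carbinol: KH, THF, 0 °C → rt
Reagents that add atoms: (trimethylsilyl)methyllithium, [Li]C[Si](C)(C)C
Why: Cerium-modified Peterson olefination, whose weakly basic organocerium reagent adds to hindered, enolisable ketones rather than deprotonating C6–H, and syn elimination from the potassium alkoxide gives the exocyclic methylene, after which C3' can no longer epimerise.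

Step 6
Reactants: 12 (1R,3R)-1-(but-3-yn-1-yl)-1,3-dimethyl-2-methylidenecyclohexane
Product: 15 (2E)-5-[(1R,3R)-1,3-dimethyl-2-methylidenecyclohexyl]-3-methylpent-2-en-1-ol, via alkenylalane 13 (not isolated), via lithium alanate 14 (not isolated)
Conditions: Me3Al, Cp2ZrCl2 (cat.), CH2Cl2, 0 °C → rt; n-BuLi, THF–hexane, −78 → 0 °C; (CH2O)n, rt; H2O
Reagents that add atoms: trimethylaluminium, C[Al](C)C; paraformaldehyde (as formaldehyde), C=O
Why: Negishi zirconium-catalysed carboalumination adds Me and Al syn with Al at the terminus, and the derived alanate attacks formaldehyde with retention, so the E-trisubstituted allylic alcohol should form while the hindered 1,1-disubstituted alkene stays inert.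

Step 7
Reactants: 15 (2E)-5-[(1R,3R)-1,3-dimethyl-2-methylidenecyclohexyl]-3-methylpent-2-en-1-ol
Product: 16 {(2S,3S)-3-[2-((1R,3R)-1,3-dimethyl-2-methylidenecyclohexyl)ethyl]-3-methyloxiran-2-yl}methanol
Conditions: Ti(OiPr)4 (cat.), L-(+)-DET (cat.), t-BuOOH, 4 Å MS, CH2Cl2, −20 °C
Reagents that add atoms: tert-butyl hydroperoxide, CC(C)(C)OO
Why: Sharpless asymmetric epoxidation under reagent control, where L-(+)-tartrate converts an E-3-methylalk-2-en-1-ol (geraniol type) into the (2S,3S)-epoxide and thereby fixes the oxygen-bearing centre that becomes C2, the isolated methylidene group not being a substrate.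

Step 8
Reactants: 16 {(2S,3S)-3-[2-((1R,3R)-1,3-dimethyl-2-methylidenecyclohexyl)ethyl]-3-methyloxiran-2-yl}methanol
Product: 17 (2R,3S)-2-(chloromethyl)-3-[2-((1R,3R)-1,3-dimethyl-2-methylidenecyclohexyl)ethyl]-3-methyloxirane
Conditions: PPh3, CCl4, NaHCO3, reflux
Reagents that add atoms: carbon tetrachloride, ClC(Cl)(Cl)Cl
Why: Appel reaction, an SN2 displacement at the primary carbon under buffered conditions that leaves the oxirane and both of its centres intact (the C2 descriptor changes only because Cl outranks O).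

Step 9
Reactants: 17 (2R,3S)-2-(chloromethyl)-3-[2-((1R,3R)-1,3-dimethyl-2-methylidenecyclohexyl)ethyl]-3-methyloxirane
Product: 18 (3S)-5-[(1R,3R)-1,3-dimethyl-2-methylidenecyclohexyl]-3-methylpent-1-yn-3-ol
Conditions: n-BuLi (3.3 equiv), THF, −78 → −30 °C; H2O
Reagents that add atoms: none
Why: Base-induced double elimination of a 2,3-epoxy chloride, in which lithiation next to chlorine opens the oxirane by β-elimination and loss of HCl then gives the terminal alkyne, the tertiary C–O bond staying intact so that the S configuration is carried over.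

Step 10
Reactants: 19 catechol
Product: 20 4,5-dimethoxycyclohexa-3,5-diene-1,2-dione
Conditions: NaIO3, MeOH, rt
Reagents that add atoms: methanol, CO
Why: Oxidation to o-benzoquinone followed twice by 1,4-addition of methanol and re-oxidation, a known one-pot entry to this stable, doubly vinylogous ester quinone.

Step 11
Reactants: 20 4,5-dimethoxycyclohexa-3,5-diene-1,2-dione
Product: 22 [(4,5-dimethoxy-1,2-phenylene)bis(oxy)]bis[tert-butyl(dimethyl)silane], via 4,5-dimethoxycatechol 21 (not isolated)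
Conditions: H2 (1 atm), Pd/C, THF, rt; Ar purge; TBSCl, imidazole, DMF, rt
Reagents that add atoms: tert-butyldimethylsilyl chloride, CC(C)(C)[Si](C)(C)Cl
Why: Catalytic hydrogenation of the quinone and standard silyl ether formation on the air-sensitive catechol in the same flask, fluoride-labile groups being chosen because the later tertiary allylic alcohol would not stand acidic deprotection.

Step 12
Reactants: 22 [(4,5-dimethoxy-1,2-phenylene)bis(oxy)]bis[tert-butyl(dimethyl)silane]
Product: 23 [(3-iodo-4,5-dimethoxy-1,2-phenylene)bis(oxy)]bis[tert-butyl(dimethyl)silane]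
Conditions: NIS (1.0 equiv), TFA (cat.), MeCN, 0 °C → rt, dark
Reagents that add atoms: N-iodosuccinimide, O=C1CCC(=O)N1I
Why: Electrophilic aromatic iodination of a tetra-oxygenated benzene whose only two free positions are equivalent, so regiochemistry is not an issue and one equivalent of reagent should stop at the mono-iodide.

Step 13
Reactants: 18 (3S)-5-[(1R,3R)-1,3-dimethyl-2-methylidenecyclohexyl]-3-methylpent-1-yn-3-ol; 23 [(3-iodo-4,5-dimethoxy-1,2-phenylene)bis(oxy)]bis[tert-butyl(dimethyl)silane]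
Product: 24 (3S)-1-{2,3-bis[(tert-butyldimethylsilyl)oxy]-5,6-dimethoxyphenyl}-5-[(1R,3R)-1,3-dimethyl-2-methylidenecyclohexyl]-3-methylpent-1-yn-3-ol
Conditions: PdCl2(PPh3)2 (cat.), CuI (cat.), Et3N–DMF, 55 °C, degassed
Reagents that add atoms: none
Why: Sonogashira coupling of an aryl iodide with an unprotected tertiary propargylic alcohol, a class of alkyne that couples well, while the silyl ether ortho to the new alkyne blocks benzofuran formation.

Step 14
Reactants: 24 (3S)-1-{2,3-bis[(tert-butyldimethylsilyl)oxy]-5,6-dimethoxyphenyl}-5-[(1R,3R)-1,3-dimethyl-2-methylidenecyclohexyl]-3-methylpent-1-yn-3-ol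
Product: 25 (1Z,3S)-1-{2,3-bis[(tert-butyldimethylsilyl)oxy]-5,6-dimethoxyphenyl}-5-[(1R,3R)-1,3-dimethyl-2-methylidenecyclohexyl]-3-methylpent-1-en-3-ol
Conditions: H2 (1 atm), Lindlar catalyst, quinoline, EtOAc, rt
Reagents that add atoms: none
Why: Lindlar semihydrogenation delivers H2 syn and should give the Z-alkene, the poisoned catalyst sparing the hindered methylidene group.

Step 15
Reactants: 25 (1Z,3S)-1-{2,3-bis[(tert-butyldimethylsilyl)oxy]-5,6-dimethoxyphenyl}-5-[(1R,3R)-1,3-dimethyl-2-methylidenecyclohexyl]-3-methylpent-1-en-3-ol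
Product: 27 3-[(1Z,3S)-5-((1R,3R)-1,3-dimethyl-2-methylidenecyclohexyl)-3-hydroxy-3-methylpent-1-en-1-yl]-4,5-dimethoxycyclohexa-3,5-diene-1,2-dione, via free catechol 26 (not isolated)
Conditions: TBAF–AcOH (1:1, 2.2 equiv), THF, 0 °C, Ar; then Ag2O, Na2SO4, Et2O, 0 °C → rt, dark
Reagents that add atoms: none
Why: Buffered fluoride desilylation followed at once by silver(I) oxide oxidation of the catechol to the o-quinone, the non-acidic medium and the immediate oxidation avoiding dehydrative closure of the C5 phenol onto the allylic carbinol, which would give a regioisomeric and racemised chromene.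

Step 16
Reactants: 27 3-[(1Z,3S)-5-((1R,3R)-1,3-dimethyl-2-methylidenecyclohexyl)-3-hydroxy-3-methylpent-1-en-1-yl]-4,5-dimethoxycyclohexa-3,5-diene-1,2-dione
Product: 28 (2S)-2-[2-((1R,3R)-1,3-dimethyl-2-methylidenecyclohexyl)ethyl]-8-methoxy-2-methyl-2H-chromene-5,6-dione
Conditions: PPTS (cat.), 5 Å MS, PhMe, rt → 45 °C, Ar, dark
Reagents that add atoms: none
Why: Mild acid activates the C5 carbonyl oxygen, the tertiary hydroxyl adds to C8a (β-carbon of the C8a=C4a–C5=O vinylogous ester), and the mixed-ketal adduct expels methanol, which the sieves bind, so the quinone is restored with O1 in place of the methoxy oxygen. The closest known reaction type is the alkoxy exchange (addition–elimination, vinylogous transesterification) of alkoxyquinones and the closure of hydroxyalkyl alkoxyquinones to pyranoquinones; only the tertiary nucleophile is more demanding than usual. The pyran ring closes in a 6-endo-trig mode with respect to C8a=C4a, which the Z-alkene makes geometrically easy. No stereocentre is created, and C2 keeps its S configuration because the carbinol reacts through oxygen and its C–O bond is never broken, ionisation being disfavoured by the electron-poor quinone on the allyl system. The hydroxyl can also reach the C5 carbonyl carbon, but that hemiketal forms reversibly and leads nowhere, whereas removal of methanol makes exchange at C8a irreversible, and the C8 methoxy carbon lies beyond the reach of the short Z-tether, so only the C8a methoxy group is replaced. Exclusion of light guards against electrocyclic opening of the 2H-pyran, the one process that could erode C2.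

Step 17
Reactants: 28 (2S)-2-[2-((1R,3R)-1,3-dimethyl-2-methylidenecyclohexyl)ethyl]-8-methoxy-2-methyl-2H-chromene-5,6-dione
Product: 29 (2S)-2-[2-((1R,3R)-1,3-dimethyl-2-methylidenecyclohexyl)ethyl]-8-methoxy-2-methyl-2H-chromene-5,6-diol (target)
Conditions: Na2S2O4, EtOAc–H2O (degassed), rt
Reagents that add atoms: none
Why: Dithionite reduction of an o-quinone to its catechol, a mild two-electron reduction that touches neither alkene nor any stereocentre and leaves no protecting group to remove.

Compound list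

1 | 2,6-dimethylcyclohexan-1-one (cis/trans mixture) | CC1CCCC(C)C1=O | starting material
2 | (S)-1-phenylethan-1-amine | C[C@H](N)c1ccccc1 | starting material
3 | but-3-en-2-one (methyl vinyl ketone) | C=CC(C)=O | starting material
4 | 2,6-dimethyl-N-[(1S)-1-phenylethyl]cyclohexan-1-imine | CC1CCCC(C)C1=N[C@@H](C)c1ccccc1 | intermediate
5 | 4-[(1R)-1,3-dimethyl-2-{[(1S)-1-phenylethyl]imino}cyclohexyl]butan-2-one | C[C@@H](c2ccccc2)N=C1C(C)CCC[C@]1(C)CCC(C)=O | intermediate
6 | (2R)-2,6-dimethyl-2-(3-oxobutyl)cyclohexan-1-one (C6 epimers) | O=C1C(C)CCC[C@]1(C)CCC(C)=O | intermediate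
7 | (4aR,8R)-4a,8-dimethyl-4,4a,5,6,7,8-hexahydronaphthalen-2(3H)-one | O=C2C=C1[C@H](C)CCC[C@]1(C)CC2 | intermediate
8 | (4aR,8R)-1,8a-epoxy-4a,8-dimethyloctahydronaphthalen-2(1H)-one (epoxide epimers) | O=C2C3OC31[C@H](C)CCC[C@]1(C)CC2 | intermediate
9 | 4-methylbenzenesulfonylhydrazone of 8 | Cc4ccc(cc4)S(=O)(=O)NN=C2C3OC31[C@H](C)CCC[C@]1(C)CC2 | intermediate
10 | (2R,6R)-2-(but-3-yn-1-yl)-2,6-dimethylcyclohexan-1-one | O=C1[C@H](C)CCC[C@]1(C)CCC#C | intermediate
11 | (2R,6R)-2-(but-3-yn-1-yl)-2,6-dimethyl-1-[(trimethylsilyl)methyl]cyclohexan-1-ol (C1 epimers) | C[Si](C)(C)CC1(O)[C@H](C)CCC[C@]1(C)CCC#C | intermediate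
12 | (1R,3R)-1-(but-3-yn-1-yl)-1,3-dimethyl-2-methylidenecyclohexane | C=C1[C@H](C)CCC[C@]1(C)CCC#C | intermediate
13 | [(1E)-4-((1R,3R)-1,3-dimethyl-2-methylidenecyclohexyl)-2-methylbut-1-en-1-yl]dimethylalane | C=C1[C@H](C)CCC[C@]1(C)CC/C(C)=C/[Al](C)C | intermediate
14 | lithium butyl[(1E)-4-((1R,3R)-1,3-dimethyl-2-methylidenecyclohexyl)-2-methylbut-1-en-1-yl]dimethylalanate | [Li+].C=C1[C@H](C)CCC[C@]1(C)CC/C(C)=C/[Al-](C)(C)CCCC | intermediate
15 | (2E)-5-[(1R,3R)-1,3-dimethyl-2-methylidenecyclohexyl]-3-methylpent-2-en-1-ol | C=C1[C@H](C)CCC[C@]1(C)CC/C(C)=C/CO | intermediate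
16 | {(2S,3S)-3-[2-((1R,3R)-1,3-dimethyl-2-methylidenecyclohexyl)ethyl]-3-methyloxiran-2-yl}methanol | C=C1[C@H](C)CCC[C@]1(C)CC[C@]2(C)O[C@H]2CO | intermediate
17 | (2R,3S)-2-(chloromethyl)-3-[2-((1R,3R)-1,3-dimethyl-2-methylidenecyclohexyl)ethyl]-3-methyloxirane | C=C1[C@H](C)CCC[C@]1(C)CC[C@]2(C)O[C@H]2CCl | intermediate
18 | (3S)-5-[(1R,3R)-1,3-dimethyl-2-methylidenecyclohexyl]-3-methylpent-1-yn-3-ol | C=C1[C@H](C)CCC[C@]1(C)CC[C@](C)(O)C#C | intermediate
19 | catechol | Oc1ccccc1O | starting material
20 | 4,5-dimethoxycyclohexa-3,5-diene-1,2-dione | COC1=CC(=O)C(=O)C=C1OC | intermediate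
21 | 4,5-dimethoxybenzene-1,2-diol | COc1cc(O)c(O)cc1OC | intermediate
22 | [(4,5-dimethoxy-1,2-phenylene)bis(oxy)]bis[tert-butyl(dimethyl)silane] | COc1cc(O[Si](C)(C)C(C)(C)C)c(O[Si](C)(C)C(C)(C)C)cc1OC | intermediate
23 | [(3-iodo-4,5-dimethoxy-1,2-phenylene)bis(oxy)]bis[tert-butyl(dimethyl)silane] | COc1cc(O[Si](C)(C)C(C)(C)C)c(O[Si](C)(C)C(C)(C)C)c(I)c1OC | intermediate
24 | (3S)-1-{2,3-bis[(tert-butyldimethylsilyl)oxy]-5,6-dimethoxyphenyl}-5-[(1R,3R)-1,3-dimethyl-2-methylidenecyclohexyl]-3-methylpent-1-yn-3-ol | C=C1[C@H](C)CCC[C@]1(C)CC[C@](C)(O)C#Cc2c(OC)c(OC)cc(O[Si](C)(C)C(C)(C)C)c2O[Si](C)(C)C(C)(C)C | intermediate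
25 | (1Z,3S)-1-{2,3-bis[(tert-butyldimethylsilyl)oxy]-5,6-dimethoxyphenyl}-5-[(1R,3R)-1,3-dimethyl-2-methylidenecyclohexyl]-3-methylpent-1-en-3-ol | C=C1[C@H](C)CCC[C@]1(C)CC[C@](C)(O)/C=C\c2c(OC)c(OC)cc(O[Si](C)(C)C(C)(C)C)c2O[Si](C)(C)C(C)(C)C | intermediate
26 | 3-[(1Z,3S)-5-((1R,3R)-1,3-dimethyl-2-methylidenecyclohexyl)-3-hydroxy-3-methylpent-1-en-1-yl]-4,5-dimethoxybenzene-1,2-diol | C=C1[C@H](C)CCC[C@]1(C)CC[C@](C)(O)/C=C\c2c(OC)c(OC)cc(O)c2O | intermediate
27 | 3-[(1Z,3S)-5-((1R,3R)-1,3-dimethyl-2-methylidenecyclohexyl)-3-hydroxy-3-methylpent-1-en-1-yl]-4,5-dimethoxycyclohexa-3,5-diene-1,2-dione | C=C1[C@H](C)CCC[C@]1(C)CC[C@](C)(O)/C=C\C2=C(OC)C(OC)=CC(=O)C2=O | intermediate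
28 | (2S)-2-[2-((1R,3R)-1,3-dimethyl-2-methylidenecyclohexyl)ethyl]-8-methoxy-2-methyl-2H-chromene-5,6-dione | C=C1[C@H](C)CCC[C@]1(C)CC[C@@]1(C)C=CC2=C(O1)C(OC)=CC(=O)C2=O | intermediate
29 | (2S)-2-[2-((1R,3R)-1,3-dimethyl-2-methylidenecyclohexyl)ethyl]-8-methoxy-2-methyl-2H-chromene-5,6-diol | C=C1[C@H](C)CCC[C@]1(C)CC[C@@]1(C)C=Cc2c(O)c(O)cc(OC)c2O1 | target

Total step count: 17. Longest linear sequence: 14 (steps 1–9 and 13–17).

Steps most likely to fail

1. Step 16. Addition of the hindered tertiary hydroxyl to the fully substituted C8a may be slower than self-condensation of the quinone or hydrolytic loss of a methoxy group. The substrate may also simply rest as the C5 hemiketal. The fallback sets out from 18 and rejoins the route at 28.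
   - Commercial 2-hydroxy-5-methoxybenzaldehyde is iodinated ortho to the phenol (NIS) to 2-hydroxy-3-iodo-5-methoxybenzaldehyde F1.
   - Dakin oxidation (H2O2, NaOH) gives 3-iodo-5-methoxybenzene-1,2-diol F2, and TBSCl/imidazole gives its bis-silyl ether F3.
   - Sonogashira coupling with 18 gives the aryl alkyne F4, and Lindlar reduction gives the Z-alkene F5.
   - Buffered TBAF gives the catechol F6, and excess Ag2O gives the 5-methoxy-o-quinone F7, which carries hydrogen instead of methoxy at C8a.
   - The carbinol then adds 1,4 to an unsubstituted, far less crowded β-carbon. This is the same alcohol-to-o-quinone addition with re-oxidation that builds 20 in step 10.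
   - The adduct tautomerises to catechol 29, and the excess oxidant takes it on to 28.

2. Step 5. Addition to a carbonyl flanked by a quaternary and a tertiary carbon may stall, and any enolisation would scramble C6. The fallback sets out from 10 and returns at 12.
   - Dimethylsulfonium methylide (Me3SI, n-BuLi, THF, 0 °C; Corey–Chaykovsky reaction) is a much smaller carbon nucleophile and gives the spiro-epoxide F8.
   - LiPPh2 opens it at the CH2 terminus to the β-hydroxy phosphine F9 (as its lithium alkoxide).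
   - MeI quaternises phosphorus to the betaine F10, which collapses in a Wittig-type syn elimination to 12.

3. Step 13. Oxidative addition at an electron-rich iodide flanked by OMe and OTBS may be slow. That would leave room for oxidative alkyne homocoupling, and for loss of the ortho silyl group followed by 5-endo cyclisation to a benzofuran. The fallback sets out from 18 and 23 and returns at 25, so it also bypasses step 14.
   - The polarity is inverted, so that palladium inserts into an unhindered vinyl iodide.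
   - 18 is iodinated at the alkyne terminus (NIS, cat. AgNO3, acetone) to the iodoalkyne F11.
   - Diimide (2-nitrobenzenesulfonyl hydrazide, Et3N) reduces F11 by syn hydrogen transfer to the (Z)-vinyl iodide F12.
   - 23 is turned by iodine–magnesium exchange (iPrMgCl·LiCl, THF, −20 °C) into the aryl Grignard reagent F13, and with ZnCl2 into the arylzinc chloride F14.
   - Negishi coupling of F12 with a slight excess of F14 (Pd/SPhos, THF, rt) proceeds with retention of alkene geometry and gives 25.

Further compounds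

F1 | step 16 | 2-hydroxy-3-iodo-5-methoxybenzaldehyde | COc1cc(I)c(O)c(C=O)c1
F2 | step 16 | 3-iodo-5-methoxybenzene-1,2-diol | COc1cc(O)c(O)c(I)c1
F3 | step 16 | [(3-iodo-5-methoxy-1,2-phenylene)bis(oxy)]bis[tert-butyl(dimethyl)silane] | COc1cc(O[Si](C)(C)C(C)(C)C)c(O[Si](C)(C)C(C)(C)C)c(I)c1
F4 | step 16 | (3S)-1-{2,3-bis[(tert-butyldimethylsilyl)oxy]-5-methoxyphenyl}-5-[(1R,3R)-1,3-dimethyl-2-methylidenecyclohexyl]-3-methylpent-1-yn-3-ol | C=C1[C@H](C)CCC[C@]1(C)CC[C@](C)(O)C#Cc2cc(OC)cc(O[Si](C)(C)C(C)(C)C)c2O[Si](C)(C)C(C)(C)C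
F5 | step 16 | (1Z,3S)-1-{2,3-bis[(tert-butyldimethylsilyl)oxy]-5-methoxyphenyl}-5-[(1R,3R)-1,3-dimethyl-2-methylidenecyclohexyl]-3-methylpent-1-en-3-ol | C=C1[C@H](C)CCC[C@]1(C)CC[C@](C)(O)/C=C\c2cc(OC)cc(O[Si](C)(C)C(C)(C)C)c2O[Si](C)(C)C(C)(C)C
F6 | step 16 | 3-[(1Z,3S)-5-((1R,3R)-1,3-dimethyl-2-methylidenecyclohexyl)-3-hydroxy-3-methylpent-1-en-1-yl]-5-methoxybenzene-1,2-diol | C=C1[C@H](C)CCC[C@]1(C)CC[C@](C)(O)/C=C\c2cc(OC)cc(O)c2O
F7 | step 16 | 3-[(1Z,3S)-5-((1R,3R)-1,3-dimethyl-2-methylidenecyclohexyl)-3-hydroxy-3-methylpent-1-en-1-yl]-5-methoxycyclohexa-3,5-diene-1,2-dione | C=C1[C@H](C)CCC[C@]1(C)CC[C@](C)(O)/C=C\C2=CC(OC)=CC(=O)C2=O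
F8 | step 5 | (4R,8R)-4-(but-3-yn-1-yl)-4,8-dimethyl-1-oxaspiro[2.5]octane (spiro-centre epimers) | C1OC12[C@H](C)CCC[C@]2(C)CCC#C
F9 | step 5 | (2R,6R)-2-(but-3-yn-1-yl)-1-[(diphenylphosphanyl)methyl]-2,6-dimethylcyclohexan-1-ol | OC1(CP(c2ccccc2)c2ccccc2)[C@H](C)CCC[C@]1(C)CCC#C
F10 | step 5 | (2R,6R)-2-(but-3-yn-1-yl)-2,6-dimethyl-1-{[methyl(diphenyl)phosphonio]methyl}cyclohexan-1-olate | [O-]C1(C[P+](C)(c2ccccc2)c2ccccc2)[C@H](C)CCC[C@]1(C)CCC#C
F11 | step 13 | (3S)-5-[(1R,3R)-1,3-dimethyl-2-methylidenecyclohexyl]-1-iodo-3-methylpent-1-yn-3-ol | C=C1[C@H](C)CCC[C@]1(C)CC[C@](C)(O)C#CI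
F12 | step 13 | (1Z,3S)-5-[(1R,3R)-1,3-dimethyl-2-methylidenecyclohexyl]-1-iodo-3-methylpent-1-en-3-ol | C=C1[C@H](C)CCC[C@]1(C)CC[C@](C)(O)/C=C\I
F13 | step 13 | {2,3-bis[(tert-butyldimethylsilyl)oxy]-5,6-dimethoxyphenyl}magnesium chloride | COc1cc(O[Si](C)(C)C(C)(C)C)c(O[Si](C)(C)C(C)(C)C)c([Mg]Cl)c1OC
F14 | step 13 | {2,3-bis[(tert-butyldimethylsilyl)oxy]-5,6-dimethoxyphenyl}zinc chloride | COc1cc(O[Si](C)(C)C(C)(C)C)c(O[Si](C)(C)C(C)(C)C)c([Zn]Cl)c1OC
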